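**Plan**

- The target is a biflavone with no stereocentres. C3' of ring B of unit 1 (5-hydroxy-7-methoxyflavone) is bonded to C3 of unit 2 (5,7,4'-trihydroxyflavone). The only geometric element on the way is a Z vinyl ether, set by anti oxa-Michael addition.
- Retrosynthetic cuts, in order: the five ethers (four benzyl, one chelated methyl); C4–C4a of unit 1 (Friedel-Crafts acylation); the ester; the biaryl bond C3(unit 2)–C3'(ring B) (Suzuki); O1–C2 of unit 1 (oxa-Michael); C2–C1' as an aryl–alkyne bond (Sonogashira).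
- Forward: unit 2 is bought as apigenin and armed by benzylation and C3 iodination. The ring B piece grows from 2-bromo-4-iodophenol by alkynylation, phenol addition and borylation. The two halves are joined, and ring C of unit 1, the only ring made, closes last before deprotection.
- Enabling feature: ring A of unit 1 comes from symmetrical 3,5-dimethoxyphenol. Its ether oxygen becomes O1 and its two equivalent ortho carbons offer C4a, so C4–C4a can form in one sense only. The 5-methoxy group, peri to the C4 carbonyl, is the one BCl3 removes; the 7-methoxy group stays.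

Key step: step 9

Remark: apigenin and 2-bromo-4-iodophenol are taken as purchasable; the vinyl ethers 10 to 14 are drawn as the Z isomers expected from anti addition, and a minor E isomer would be carried along because acid should equilibrate the two before ring closure.

**Route**

Step 1
Reactants: 1 apigenin, 5,7-dihydroxy-2-(4-hydroxyphenyl)-4H-chromen-4-one
Product: 2 5,7-bis(benzyloxy)-2-[4-(benzyloxy)phenyl]-4H-chromen-4-one
Conditions: BnBr (4.5 equiv), K2CO3 (6 equiv), DMF, 80 °C
Reagents that add atoms: benzyl bromide, BrCc1ccccc1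
Why: Williamson ether synthesis in which carbonate in DMF alkylates the 7- and 4'-phenoxides quickly and, with heat and excess halide, also the hydrogen-bonded 5-OH, which should give the tribenzyl ether.

Step 2
Reactants: 2 5,7-bis(benzyloxy)-2-[4-(benzyloxy)phenyl]-4H-chromen-4-one
Product: 4 5,7-bis(benzyloxy)-2-[4-(benzyloxy)phenyl]-3-iodo-4H-chromen-4-one, via 3-lithioflavone 3 (not isolated)
Conditions: LiN(i-Pr)2 (1.3 equiv), THF, −78 °C; then I2 (1.5 equiv), −78 → 0 °C; aq. Na2S2O3 work-up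
Reagents that add atoms: iodine, II
Why: Directed deprotonation–iodination, in which the amide base removes the C3 proton (the only vinylic C–H, next to the carbonyl) and iodine traps the vinyllithium, so that iodine goes to C3 and the C6/C8 attack of an electrophilic iodination on the dialkoxy ring is avoided.

Step 3
Reactants: 5 2-bromo-4-iodophenol
Product: 6 1-(benzyloxy)-2-bromo-4-iodobenzene
Conditions: BnBr (1.1 equiv), K2CO3 (1.5 equiv), acetone, reflux
Reagents that add atoms: benzyl bromide, BrCc1ccccc1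
Why: Williamson ether synthesis of a simple phenol under carbonate, both aryl halides being inert to these conditions.

Step 4
Reactants: 6 1-(benzyloxy)-2-bromo-4-iodobenzene; 7 ethyl propiolate
Product: 8 ethyl 3-[4-(benzyloxy)-3-bromophenyl]prop-2-ynoate
Conditions: Pd(PPh3)2Cl2 (3 mol%), CuI (5 mol%), K2CO3 (2 equiv), THF, 60 °C, ethyl propiolate (3 equiv) added in portions
Reagents that add atoms: none
Why: Sonogashira coupling in which zerovalent palladium inserts into the C–I bond much faster than into the C–Br bond, while K2CO3 in place of an amine base avoids conjugate addition to the propiolate.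

Step 5
Reactants: 8 ethyl 3-[4-(benzyloxy)-3-bromophenyl]prop-2-ynoate; 9 3,5-dimethoxyphenol
Product: 10 ethyl (Z)-3-[4-(benzyloxy)-3-bromophenyl]-3-(3,5-dimethoxyphenoxy)prop-2-enoate
Conditions: K2CO3 (1.2 equiv), DMF, 80 °C
Reagents that add atoms: none
Why: Base-mediated oxa-Michael addition of the phenoxide to the β-carbon of the aryl ynoate followed by anti protonation, which should give mainly the Z vinyl ether with aryloxy and ester cis and sets the future O1–C2 bond of unit 1.

Step 6
Reactants: 10 ethyl (Z)-3-[4-(benzyloxy)-3-bromophenyl]-3-(3,5-dimethoxyphenoxy)prop-2-enoate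
Product: 11 ethyl (Z)-3-[4-(benzyloxy)-3-(4,4,5,5-tetramethyl-1,3,2-dioxaborolan-2-yl)phenyl]-3-(3,5-dimethoxyphenoxy)prop-2-enoate
Conditions: B2pin2 (1.3 equiv), Pd(dppf)Cl2 (5 mol%), KOAc (3 equiv), 1,4-dioxane, 90 °C
Reagents that add atoms: bis(pinacolato)diboron, CC1(C)OB(OC1(C)C)B1OC(C)(C)C(C)(C)O1
Why: Miyaura borylation of the aryl bromide with the weak base KOAc, conditions under which the ester and the vinyl ether should be untouched.

Step 7
Reactants: 4 5,7-bis(benzyloxy)-2-[4-(benzyloxy)phenyl]-3-iodo-4H-chromen-4-one; 11 ethyl (Z)-3-[4-(benzyloxy)-3-(4,4,5,5-tetramethyl-1,3,2-dioxaborolan-2-yl)phenyl]-3-(3,5-dimethoxyphenoxy)prop-2-enoate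
Product: 12 ethyl (Z)-3-{4-(benzyloxy)-3-[5,7-bis(benzyloxy)-2-(4-benzyloxyphenyl)-4-oxo-4H-chromen-3-yl]phenyl}-3-(3,5-dimethoxyphenoxy)prop-2-enoate
Conditions: Pd(OAc)2 (5 mol%), SPhos (2-dicyclohexylphosphino-2',6'-dimethoxybiphenyl, 10 mol%), K3PO4 (3 equiv), degassed toluene/H2O 10:1, 80 °C
Reagents that add atoms: none
Why: Suzuki-Miyaura coupling in which the C3–I bond of the chromone, a vinylogous acyl iodide, adds readily to zerovalent palladium and the bulky biarylphosphine is chosen to drive transmetalation and reductive elimination at this doubly flanked carbon.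

Step 8
Reactants: 12 ethyl (Z)-3-{4-(benzyloxy)-3-[5,7-bis(benzyloxy)-2-(4-benzyloxyphenyl)-4-oxo-4H-chromen-3-yl]phenyl}-3-(3,5-dimethoxyphenoxy)prop-2-enoate
Product: 13 (Z)-3-{4-(benzyloxy)-3-[5,7-bis(benzyloxy)-2-(4-benzyloxyphenyl)-4-oxo-4H-chromen-3-yl]phenyl}-3-(3,5-dimethoxyphenoxy)prop-2-enoic acid
Conditions: LiOH·H2O (5 equiv), THF/H2O 3:1, 40 °C; then 1 M HCl to pH 3 at 0 °C
Reagents that add atoms: lithium hydroxide, [Li+].[OH-]
Why: Saponification (acyl–oxygen cleavage by hydroxide) of the ethyl ester under mild conditions without alcohol cosolvent, so that no alkoxide can exchange the aryloxy group and the chromone of unit 2 is not opened.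

Step 9
Reactants: 13 (Z)-3-{4-(benzyloxy)-3-[5,7-bis(benzyloxy)-2-(4-benzyloxyphenyl)-4-oxo-4H-chromen-3-yl]phenyl}-3-(3,5-dimethoxyphenoxy)prop-2-enoic acid
Product: 15 5,7-bis(benzyloxy)-2-[4-(benzyloxy)phenyl]-3-[2-(benzyloxy)-5-(5,7-dimethoxy-4-oxo-4H-chromen-2-yl)phenyl]-4H-chromen-4-one, via mixed trifluoroacetic anhydride 14 (not isolated)
Conditions: (CF3CO)2O (3 equiv), CH2Cl2, 0 °C → rt; aq. NaHCO3 work-up
Reagents that add atoms: none
Why: Trifluoroacetic anhydride turns the acid into the mixed anhydride 14, which acts as an acylium equivalent; the ortho carbon of the 3,5-dimethoxyphenoxy ring, activated by the ether oxygen beside it and by the ortho and para methoxy groups, attacks the acyl carbon, and the Wheland intermediate loses a proton to give the C4 carbonyl bonded to C4a. The closest known reaction is the Ruhemann flavone synthesis, an intramolecular Friedel-Crafts acylation of a β-aryloxycinnamic acid. Ring C of unit 1, the one ring formed, closes as a six-membered ring by 6-exo-trig attack on the anhydride carbonyl (6-exo-dig if the free acylium ion is the electrophile), the cis double bond lying inside the new ring. No stereocentre is created. The step needs flavone and not coumarin connectivity, a single ring position, and closure onto the phenoxy ring and not onto ring B (indenone formation): the O1–C2 bond is already in place, the two ortho carbons of the symmetrical ring are the same, and ring B stands trans to the carboxyl and is not activated at the carbons that could be reached. An E isomer, if present, should equilibrate with the Z acid by reversible protonation at the α-carbon of the vinyl ether and so be drawn into the same product.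

Step 10
Reactants: 15 5,7-bis(benzyloxy)-2-[4-(benzyloxy)phenyl]-3-[2-(benzyloxy)-5-(5,7-dimethoxy-4-oxo-4H-chromen-2-yl)phenyl]-4H-chromen-4-one
Product: 16 5-hydroxy-2-{4-hydroxy-3-[5,7-dihydroxy-2-(4-hydroxyphenyl)-4-oxo-4H-chromen-3-yl]phenyl}-7-methoxy-4H-chromen-4-one (target)
Conditions: BCl3 (1 M in CH2Cl2, 12 equiv), C6HMe5 (12 equiv), CH2Cl2, −78 °C → rt; MeOH quench, aqueous work-up
Reagents that add atoms: none
Why: Lewis acid ether cleavage in which BCl3 removes the four aryl benzyl ethers while pentamethylbenzene traps the benzyl cations, and on warming the boron chelated between the C4 carbonyl and the 5-methoxy oxygen of unit 1 delivers chloride to that methyl group only, the unchelated 7-methoxy group being left.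

**Compound list**

1 | apigenin, 5,7-dihydroxy-2-(4-hydroxyphenyl)-4H-chromen-4-one | O=c1cc(-c2ccc(O)cc2)oc2cc(O)cc(O)c12 | starting material
2 | 5,7-bis(benzyloxy)-2-[4-(benzyloxy)phenyl]-4H-chromen-4-one | O=c1cc(-c2ccc(OCc3ccccc3)cc2)oc2cc(OCc3ccccc3)cc(OCc3ccccc3)c12 | intermediate
3 | {5,7-bis(benzyloxy)-2-[4-(benzyloxy)phenyl]-4-oxo-4H-chromen-3-yl}lithium | [Li]c1c(-c2ccc(OCc3ccccc3)cc2)oc2cc(OCc3ccccc3)cc(OCc3ccccc3)c2c1=O | intermediate (not isolated)
4 | 5,7-bis(benzyloxy)-2-[4-(benzyloxy)phenyl]-3-iodo-4H-chromen-4-one | O=c1c(I)c(-c2ccc(OCc3ccccc3)cc2)oc2cc(OCc3ccccc3)cc(OCc3ccccc3)c12 | intermediate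
5 | 2-bromo-4-iodophenol | Oc1ccc(I)cc1Br | starting material
6 | 1-(benzyloxy)-2-bromo-4-iodobenzene | Brc1cc(I)ccc1OCc1ccccc1 | intermediate
7 | ethyl propiolate | CCOC(=O)C#C | starting material
8 | ethyl 3-[4-(benzyloxy)-3-bromophenyl]prop-2-ynoate | CCOC(=O)C#Cc1ccc(OCc2ccccc2)c(Br)c1 | intermediate
9 | 3,5-dimethoxyphenol | COc1cc(O)cc(OC)c1 | starting material
10 | ethyl (Z)-3-[4-(benzyloxy)-3-bromophenyl]-3-(3,5-dimethoxyphenoxy)prop-2-enoate | CCOC(=O)/C=C(\Oc1cc(OC)cc(OC)c1)c1ccc(OCc2ccccc2)c(Br)c1 | intermediate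
11 | ethyl (Z)-3-[4-(benzyloxy)-3-(4,4,5,5-tetramethyl-1,3,2-dioxaborolan-2-yl)phenyl]-3-(3,5-dimethoxyphenoxy)prop-2-enoate | CCOC(=O)/C=C(\Oc1cc(OC)cc(OC)c1)c1ccc(OCc2ccccc2)c(B2OC(C)(C)C(C)(C)O2)c1 | intermediate
12 | ethyl (Z)-3-{4-(benzyloxy)-3-[5,7-bis(benzyloxy)-2-(4-benzyloxyphenyl)-4-oxo-4H-chromen-3-yl]phenyl}-3-(3,5-dimethoxyphenoxy)prop-2-enoate | CCOC(=O)/C=C(\Oc1cc(OC)cc(OC)c1)c1ccc(OCc2ccccc2)c(-c2c(-c3ccc(OCc4ccccc4)cc3)oc3cc(OCc4ccccc4)cc(OCc4ccccc4)c3c2=O)c1 | intermediate
13 | (Z)-3-{4-(benzyloxy)-3-[5,7-bis(benzyloxy)-2-(4-benzyloxyphenyl)-4-oxo-4H-chromen-3-yl]phenyl}-3-(3,5-dimethoxyphenoxy)prop-2-enoic acid | OC(=O)/C=C(\Oc1cc(OC)cc(OC)c1)c1ccc(OCc2ccccc2)c(-c2c(-c3ccc(OCc4ccccc4)cc3)oc3cc(OCc4ccccc4)cc(OCc4ccccc4)c3c2=O)c1 | intermediate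
14 | mixed anhydride of acid 13 with trifluoroacetic acid (Z) | FC(F)(F)C(=O)OC(=O)/C=C(\Oc1cc(OC)cc(OC)c1)c1ccc(OCc2ccccc2)c(-c2c(-c3ccc(OCc4ccccc4)cc3)oc3cc(OCc4ccccc4)cc(OCc4ccccc4)c3c2=O)c1 | intermediate (not isolated)
15 | 5,7-bis(benzyloxy)-2-[4-(benzyloxy)phenyl]-3-[2-(benzyloxy)-5-(5,7-dimethoxy-4-oxo-4H-chromen-2-yl)phenyl]-4H-chromen-4-one | COc1cc(OC)c2c(=O)cc(-c3ccc(OCc4ccccc4)c(-c4c(-c5ccc(OCc6ccccc6)cc5)oc5cc(OCc6ccccc6)cc(OCc6ccccc6)c5c4=O)c3)oc2c1 | intermediate
16 | 5-hydroxy-2-{4-hydroxy-3-[5,7-dihydroxy-2-(4-hydroxyphenyl)-4-oxo-4H-chromen-3-yl]phenyl}-7-methoxy-4H-chromen-4-one | COc1cc(O)c2c(=O)cc(-c3ccc(O)c(-c4c(-c5ccc(O)cc5)oc5cc(O)cc(O)c5c4=O)c3)oc2c1 | target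

**Count**

Total steps: 10. Longest linear sequence: 8 steps (5 → 16 through steps 3 to 10); the apigenin branch (steps 1 and 2) joins at step 7.

**Steps most likely to fail**

Step 9. On the large and poorly soluble acid the ring closure may be slow. Acid-promoted loss or transfer of benzyl groups, or trifluoroacetylation of the dimethoxyphenoxy ring, could then compete. The fallback closes ring C before the two units are joined; it sets out from 10 and returns at 15.
- Bromo ester 10 is saponified (LiOH·H2O, THF/H2O) to (Z)-3-[4-(benzyloxy)-3-bromophenyl]-3-(3,5-dimethoxyphenoxy)prop-2-enoic acid F1.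
- Trifluoroacetic anhydride in CH2Cl2 converts it, through its mixed trifluoroacetic anhydride F2, into 2-[4-(benzyloxy)-3-bromophenyl]-5,7-dimethoxy-4H-chromen-4-one F3, by the same Ruhemann closure on a substrate that lacks unit 2.
- Miyaura borylation (B2pin2, Pd(dppf)Cl2, KOAc, dioxane) gives 2-[4-(benzyloxy)-3-(4,4,5,5-tetramethyl-1,3,2-dioxaborolan-2-yl)phenyl]-5,7-dimethoxy-4H-chromen-4-one F4.
- Suzuki coupling of F4 with iodide 4 (Pd(OAc)2, SPhos, K3PO4) gives 15.

Step 7. Transmetalation at the doubly flanked C3 may be slow. Protodeboronation of the ortho-alkoxy boronate, reduction of the iodide, or attack of aqueous base on the vinyl ether could then outrun the coupling. The fallback reverses the polarity under anhydrous conditions; it sets out from 2 and 10 and returns at 12, and steps 2 and 6 fall away.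
- Flavone 2 is deprotonated as in step 2 (LiN(i-Pr)2, THF, −78 °C) to 3, and ZnCl2 converts this into {5,7-bis(benzyloxy)-2-[4-(benzyloxy)phenyl]-4-oxo-4H-chromen-3-yl}zinc chloride F5.
- Negishi coupling of F5 with aryl bromide 10 (Pd(OAc)2, SPhos, THF, 50 °C) gives 12.

Step 4. Base-induced oligomerisation of ethyl propiolate and oxidative alkyne homocoupling may consume the alkyne faster than the cross-coupling. The fallback brings in the ester carbon from CO2; it sets out from 6 and returns at 8.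
- Sonogashira coupling of 6 with trimethylsilylacetylene (Pd(PPh3)2Cl2, CuI, Et3N, rt, iodide-selective) gives {[4-(benzyloxy)-3-bromophenyl]ethynyl}trimethylsilane F6.
- Fluoride-mediated carboxylation (CsF, CO2 at 1 atm, DMSO, rt) gives caesium 3-[4-(benzyloxy)-3-bromophenyl]prop-2-ynoate F7.
- F7 is alkylated in the same flask with iodoethane to give 8.

**Further compounds**

F1 | step 9 | (Z)-3-[4-(benzyloxy)-3-bromophenyl]-3-(3,5-dimethoxyphenoxy)prop-2-enoic acid | OC(=O)/C=C(\Oc1cc(OC)cc(OC)c1)c1ccc(OCc2ccccc2)c(Br)c1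
F2 | step 9 | mixed anhydride of F1 with trifluoroacetic acid (Z) | FC(F)(F)C(=O)OC(=O)/C=C(\Oc1cc(OC)cc(OC)c1)c1ccc(OCc2ccccc2)c(Br)c1
F3 | step 9 | 2-[4-(benzyloxy)-3-bromophenyl]-5,7-dimethoxy-4H-chromen-4-one | COc1cc(OC)c2c(=O)cc(-c3ccc(OCc4ccccc4)c(Br)c3)oc2c1
F4 | step 9 | 2-[4-(benzyloxy)-3-(4,4,5,5-tetramethyl-1,3,2-dioxaborolan-2-yl)phenyl]-5,7-dimethoxy-4H-chromen-4-one | COc1cc(OC)c2c(=O)cc(-c3ccc(OCc4ccccc4)c(B4OC(C)(C)C(C)(C)O4)c3)oc2c1
F5 | step 7 | {5,7-bis(benzyloxy)-2-[4-(benzyloxy)phenyl]-4-oxo-4H-chromen-3-yl}zinc chloride | Cl[Zn]c1c(-c2ccc(OCc3ccccc3)cc2)oc2cc(OCc3ccccc3)cc(OCc3ccccc3)c2c1=O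
F6 | step 4 | {[4-(benzyloxy)-3-bromophenyl]ethynyl}trimethylsilane | C[Si](C)(C)C#Cc1ccc(OCc2ccccc2)c(Br)c1
F7 | step 4 | caesium 3-[4-(benzyloxy)-3-bromophenyl]prop-2-ynoate | [Cs+].[O-]C(=O)C#Cc1ccc(OCc2ccccc2)c(Br)c1
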